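**Retrosynthetic overview**

- Final step is global O-debenzylation. Both pyran rings are cut the same way (C3–C4 with O1–C2, and C3′–C4′ with O1′–C2′) into an o-quinone methide (a resorcinol ring plus its benzylic carbon) and the enamine of an arylacetaldehyde.
- Enabling feature: C4′ is a CH2 on C4a′ of ring A′, ortho to C8a′–O1′ and para to the C7′ oxygen, so ring A′, C4′ and O1′ can be generated together as the 1-oxadiene O1′=C8a′–C4a′=C4′. C3′ is benzylic to ring C, so C3′–C2′ is the CH2–CHO of an arylacetaldehyde.
- Ring C comes from methyl orsellinate: the ester carbon becomes C4, the chelated OH becomes the OMe ortho to it, the free OH ends para, and the methyl group becomes C3′.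
- A temporary isochroman ring (steps 3–5) joins the future C4 to the C3′–C2′ chain, masks the primary alcohol and stores the ring A o-quinone methide.
- Ring order: isochroman (temporary), then pyran ring of chroman 1 (step 8), then pyran ring of chroman 2 (step 12).

Key step: step 12

Assumption: primed locants are those of the second chroman (ring A′); ring A is the benzo ring of the first chroman, ring B its C3 aryl group, ring C the central ring; the lactol carbons and C1 of the isochromans are mixtures that are erased later; compounds 1, 2, 4, 6, 10, 13, 15, 22, 24 and the amine catalyst are bought.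

**Step 1**
Reactants: 1 methyl orsellinate; 2 benzyl bromide
Product: 3 methyl 4-(benzyloxy)-2-hydroxy-6-methylbenzoate
Conditions: BnBr, K2CO3, acetone, reflux
Reagents that add atoms: benzyl bromide, BrCc1ccccc1
Why: Williamson etherification should touch only the C4 hydroxyl, because the C2 hydroxyl is held in a hydrogen bond to the ester carbonyl.

**Step 2**
Reactants: 3 methyl 4-(benzyloxy)-2-hydroxy-6-methylbenzoate; 4 iodomethane
Product: 5 methyl 4-(benzyloxy)-2-methoxy-6-methylbenzoate
Conditions: MeI, K2CO3, DMF, 60 °C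
Reagents that add atoms: iodomethane, CI
Why: Forced Williamson O-methylation of the chelated phenol places the methoxy group ortho to the carbon that becomes C4.

**Step 3**
Reactants: 5 methyl 4-(benzyloxy)-2-methoxy-6-methylbenzoate; 6 formaldehyde
Product: 8 6-(benzyloxy)-8-methoxy-3,4-dihydro-1H-isochromen-1-one, via hydroxy ester 7 (not isolated)
Conditions: LiN(i-Pr)2, THF, −78 °C; HCHO (gas from cracked paraformaldehyde); −78 °C to rt; aq. NH4Cl
Reagents that add atoms: formaldehyde, C=O
Why: Lateral lithiation of the ortho-toluate gives a benzylic anion that adds to formaldehyde, and the alkoxide lactonises on warming (hydroxymethylation–lactonisation), the flanking methoxy group slowing self-condensation at the ester.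

**Step 4**
Reactants: 8 6-(benzyloxy)-8-methoxy-3,4-dihydro-1H-isochromen-1-one
Product: 9 6-(benzyloxy)-8-methoxy-3,4-dihydro-1H-isochromen-1-ol
Conditions: i-Bu2AlH, CH2Cl2, −78 °C; aq. KNaC4H4O6
Reagents that add atoms: none
Why: Partial reduction of a six-membered lactone with i-Bu2AlH should stop at the lactol because the aluminium hemiacetal survives until work-up, and the new hemiacetal centre is of no consequence.

**Step 5**
Reactants: 9 6-(benzyloxy)-8-methoxy-3,4-dihydro-1H-isochromen-1-ol; 10 5-(benzyloxy)-2-bromophenol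
Product: 12 5-(benzyloxy)-2-[6-(benzyloxy)-8-methoxy-3,4-dihydro-1H-isochromen-1-yl]phenol, via benzhydrol triol 11 (not isolated)
Conditions: 10, n-BuLi (2 equiv), THF, −78 to 0 °C; lithium salt of 9 (n-BuLi, 1 equiv), −78 °C to rt; aq. NH4Cl; then pyridinium p-toluenesulfonate (cat.), CH2Cl2, rt
Reagents that add atoms: 5-(benzyloxy)-2-bromophenol, Oc1cc(OCc2ccccc2)ccc1Br
Why: Bromine–lithium exchange on the lithium phenoxide gives an ortho-lithiophenoxide that adds to the open hydroxy-aldehyde form of the lactol (1,2-addition), and mild acid closes the electron-rich benzhydrol onto the tethered primary alcohol to give a stable cyclic ether whose racemic centre is erased in step 8.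

**Step 6**
Reactants: 13 2,3-dihydroxy-4-methoxybenzaldehyde; 2 benzyl bromide
Product: 14 2,3-bis(benzyloxy)-4-methoxybenzaldehyde
Conditions: BnBr, K2CO3, DMF, 60 °C
Reagents that add atoms: benzyl bromide, BrCc1ccccc1
Why: Double Williamson benzylation in DMF should also alkylate the chelated ortho hydroxyl.

**Step 7**
Reactants: 14 2,3-bis(benzyloxy)-4-methoxybenzaldehyde; 15 (methoxymethyl)triphenylphosphonium chloride
Product: 17 2-[2,3-bis(benzyloxy)-4-methoxyphenyl]acetaldehyde, via enol ether 16 (not isolated)
Conditions: 15, KN(SiMe3)2, THF, 0 °C; 14; then 2 M HCl, THF, rt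
Reagents that add atoms: (methoxymethyl)triphenylphosphonium chloride, COC[P+](c1ccccc1)(c1ccccc1)c1ccccc1.[Cl-]; water, O
Why: Wittig methoxymethylenation followed by acid hydrolysis of the enol ether is the standard one-carbon homologation of an aryl aldehyde to an arylacetaldehyde.

**Step 8**
Reactants: 12 5-(benzyloxy)-2-[6-(benzyloxy)-8-methoxy-3,4-dihydro-1H-isochromen-1-yl]phenol; 17 2-[2,3-bis(benzyloxy)-4-methoxyphenyl]acetaldehyde
Product: 20 chroman 1 alcohol (3R,4S), via o-quinone methide 18 (not isolated), via lactol 19 (not isolated)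
Conditions: (R)-2-[diphenyl(trimethylsilyloxy)methyl]pyrrolidine (20 mol %), (PhO)2P(O)OH (20 mol %), CHCl3, 35 °C, slow addition of 17; then Et3SiH, CF3CO2H, CH2Cl2, −40 to 0 °C
Reagents that add atoms: 2-[2,3-bis(benzyloxy)-4-methoxyphenyl]acetaldehyde, COc1ccc(CC=O)c(OCc2ccccc2)c1OCc1ccccc1
Why: Acid opens the isochroman reversibly to the (E)-o-quinone methide of ring A, which should undergo the aminocatalytic formal [4+2] annulation (enamine Michael addition then hemiacetalisation) with the (E)-enamine of 17, the CPh2OSiMe3 group of the (R)-catalyst shielding one enamine face to set C3 as R and the endo (syn-Michael) topology placing the two aryl groups trans to set C4 as S, after which Et3SiH/CF3CO2H reduces the lactol through its oxocarbenium ion (ionic hydrogenation).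

**Step 9**
Reactants: 20 chroman 1 alcohol (3R,4S)
Product: 21 chroman 1 arylacetaldehyde (3R,4S)
Conditions: Dess–Martin periodinane, CH2Cl2, 0 °C to rt
Reagents that add atoms: none
Why: Dess–Martin oxidation of the primary alcohol should stop at the aldehyde under neutral conditions and leave the benzyl ethers, the electron-rich rings and both stereocentres untouched.

**Step 10**
Reactants: 22 4-(benzyloxy)-2-hydroxybenzaldehyde
Product: 23 5-(benzyloxy)-2-(hydroxymethyl)phenol
Conditions: NaBH4, MeOH, 0 °C
Reagents that add atoms: none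
Why: Borohydride reduction of the aryl aldehyde gives the salicyl alcohol without affecting the benzyl ether.

**Step 11**
Reactants: 23 5-(benzyloxy)-2-(hydroxymethyl)phenol; 24 sodium 4-methylbenzenesulfinate
Product: 25 5-(benzyloxy)-2-[(4-methylbenzenesulfonyl)methyl]phenol
Conditions: 24, HCO2H–H2O, rt
Reagents that add atoms: sodium 4-methylbenzenesulfinate, [Na+].[O-]S(=O)c1ccc(C)cc1
Why: The benzylic alcohol, activated by the ortho hydroxyl and the para benzyloxy group, should ionise in aqueous formic acid and be captured at sulfur by the sulfinate (S-alkylation) to give a bench-stable o-quinone methide precursor.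

**Step 12**
Reactants: 21 chroman 1 arylacetaldehyde (3R,4S); 25 5-(benzyloxy)-2-[(4-methylbenzenesulfonyl)methyl]phenol
Product: 28 pentabenzyl ether of the target, via o-quinone methide 26 (not isolated), via lactol 27 (not isolated)
Conditions: (R)-2-[diphenyl(trimethylsilyloxy)methyl]pyrrolidine (20 mol %), NaHCO3, CHCl3, 0 °C to rt; filter; then Et3SiH, CF3CO2H, CH2Cl2, −40 to 0 °C
Reagents that add atoms: 5-(benzyloxy)-2-[(4-methylbenzenesulfonyl)methyl]phenol, Cc1ccc(cc1)S(=O)(=O)Cc1ccc(OCc2ccccc2)cc1O
Why: NaHCO3 eliminates sulfinate from 25 to release o-quinone methide 26 at low stationary concentration while the (R)-catalyst turns aldehyde 21 into its (E)-enamine, whose nucleophilic carbon (the future C3′) adds to the exocyclic CH2 of 26 (C4′), and the phenoxide O1′ set free closes the pyran ring on the iminium or aldehyde carbon C2′ to give lactol 27, which Et3SiH/CF3CO2H reduces in the same flask through the cyclic oxocarbenium ion. The closest known reaction type is the diarylprolinol silyl ether catalysed formal [4+2] annulation (Michael addition then hemiacetalisation) of aldehydes with o-quinone methides released from 2-(sulfonylmethyl)phenols, followed by ionic hydrogenation of a chroman-2-ol. The one ring closed is the pyran ring of the second chroman, by 6-exo-trig attack of O1′ on C2′, overall an inverse-electron-demand oxa-[4+2]. The one new stereocentre, C3′, is set by the catalyst, whose CPh2OSiMe3 group blocks one face of the (E)-enamine so that the (R)-catalyst should give 3′R whatever the two existing centres, which lie five bonds away, would prefer. The step needs cross-annulation to win over o-quinone methide oligomerisation and aldehyde self-aldol, which slow base-mediated release of 26 and the high electrophilicity of its CH2 terminus should secure, and it needs C3′ to keep its configuration, which storage of the alpha-aryl aldehyde as the closed lactol and immediate low-temperature reduction should secure. Regiochemistry is not at issue because C4′ is the only electrophilic carbon of 26 and O1′ the only nucleophile placed to reach C2′.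

**Step 13**
Reactants: 28 pentabenzyl ether of the target
Product: 29 CNP0227211.1
Conditions: H2 (1 atm), Pd/C (10 wt % Pd), THF–MeOH, rt, product handled under argon
Reagents that add atoms: none
Why: Hydrogenolysis of the five aryl benzyl ethers over Pd/C should free all phenols, and since no stereocentre carries a benzylic C–O bond only the O–CH2Ph bonds are cleaved.

**Compound list**

1 | methyl 2,4-dihydroxy-6-methylbenzoate (methyl orsellinate) | COC(=O)c1c(C)cc(O)cc1O | starting material
2 | benzyl bromide | BrCc1ccccc1 | starting material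
3 | methyl 4-(benzyloxy)-2-hydroxy-6-methylbenzoate | COC(=O)c1c(C)cc(OCc2ccccc2)cc1O | intermediate
4 | iodomethane | CI | starting material
5 | methyl 4-(benzyloxy)-2-methoxy-6-methylbenzoate | COC(=O)c1c(C)cc(OCc2ccccc2)cc1OC | intermediate
6 | formaldehyde (monomer from cracked paraformaldehyde) | C=O | starting material
7 | methyl 4-(benzyloxy)-2-(2-hydroxyethyl)-6-methoxybenzoate (formed as its lithium alkoxide) | COC(=O)c1c(CCO)cc(OCc2ccccc2)cc1OC | intermediate
8 | 6-(benzyloxy)-8-methoxy-3,4-dihydro-1H-isochromen-1-one | COc1cc(OCc2ccccc2)cc2CCOC(=O)c12 | intermediate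
9 | 6-(benzyloxy)-8-methoxy-3,4-dihydro-1H-isochromen-1-ol (racemic lactol) | COc1cc(OCc2ccccc2)cc2CCOC(O)c12 | intermediate
10 | 5-(benzyloxy)-2-bromophenol | Oc1cc(OCc2ccccc2)ccc1Br | starting material
11 | 5-(benzyloxy)-2-{[4-(benzyloxy)-2-(2-hydroxyethyl)-6-methoxyphenyl](hydroxy)methyl}phenol (racemic) | COc1cc(OCc2ccccc2)cc(CCO)c1C(O)c1ccc(OCc2ccccc2)cc1O | intermediate
12 | 5-(benzyloxy)-2-[6-(benzyloxy)-8-methoxy-3,4-dihydro-1H-isochromen-1-yl]phenol (racemic) | COc1cc(OCc2ccccc2)cc2CCOC(c3ccc(OCc4ccccc4)cc3O)c12 | intermediate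
13 | 2,3-dihydroxy-4-methoxybenzaldehyde | COc1ccc(C=O)c(O)c1O | starting material
14 | 2,3-bis(benzyloxy)-4-methoxybenzaldehyde | COc1ccc(C=O)c(OCc2ccccc2)c1OCc1ccccc1 | intermediate
15 | (methoxymethyl)triphenylphosphonium chloride | COC[P+](c1ccccc1)(c1ccccc1)c1ccccc1.[Cl-] | starting material
16 | 2,3-bis(benzyloxy)-4-methoxy-1-(2-methoxyethenyl)benzene (E/Z mixture) | COC=Cc1ccc(OC)c(OCc2ccccc2)c1OCc1ccccc1 | intermediate
17 | 2-[2,3-bis(benzyloxy)-4-methoxyphenyl]acetaldehyde | COc1ccc(CC=O)c(OCc2ccccc2)c1OCc1ccccc1 | intermediate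
18 | 3-(benzyloxy)-6-{[4-(benzyloxy)-2-(2-hydroxyethyl)-6-methoxyphenyl]methylidene}cyclohexa-2,4-dien-1-one (o-quinone methide of ring A) | COc1cc(OCc2ccccc2)cc(CCO)c1C=C1C=CC(OCc2ccccc2)=CC1=O | intermediate
19 | (3R,4S)-7-(benzyloxy)-4-[4-(benzyloxy)-2-(2-hydroxyethyl)-6-methoxyphenyl]-3-[2,3-bis(benzyloxy)-4-methoxyphenyl]-3,4-dihydro-2H-chromen-2-ol (C2 epimers) | COc1ccc([C@@H]2C(O)Oc3cc(OCc4ccccc4)ccc3[C@H]2c2c(OC)cc(OCc3ccccc3)cc2CCO)c(OCc2ccccc2)c1OCc1ccccc1 | intermediate
20 | 2-{5-(benzyloxy)-2-[(3R,4S)-7-(benzyloxy)-3-[2,3-bis(benzyloxy)-4-methoxyphenyl]-3,4-dihydro-2H-chromen-4-yl]-3-methoxyphenyl}ethan-1-ol | COc1ccc([C@@H]2COc3cc(OCc4ccccc4)ccc3[C@H]2c2c(OC)cc(OCc3ccccc3)cc2CCO)c(OCc2ccccc2)c1OCc1ccccc1 | intermediate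
21 | 2-{5-(benzyloxy)-2-[(3R,4S)-7-(benzyloxy)-3-[2,3-bis(benzyloxy)-4-methoxyphenyl]-3,4-dihydro-2H-chromen-4-yl]-3-methoxyphenyl}acetaldehyde | COc1ccc([C@@H]2COc3cc(OCc4ccccc4)ccc3[C@H]2c2c(OC)cc(OCc3ccccc3)cc2CC=O)c(OCc2ccccc2)c1OCc1ccccc1 | intermediate
22 | 4-(benzyloxy)-2-hydroxybenzaldehyde | O=Cc1ccc(OCc2ccccc2)cc1O | starting material
23 | 5-(benzyloxy)-2-(hydroxymethyl)phenol | OCc1ccc(OCc2ccccc2)cc1O | intermediate
24 | sodium 4-methylbenzenesulfinate | [Na+].[O-]S(=O)c1ccc(C)cc1 | starting material
25 | 5-(benzyloxy)-2-[(4-methylbenzenesulfonyl)methyl]phenol | Cc1ccc(cc1)S(=O)(=O)Cc1ccc(OCc2ccccc2)cc1O | intermediate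
26 | 3-(benzyloxy)-6-methylidenecyclohexa-2,4-dien-1-one (o-quinone methide of ring A′) | C=C1C=CC(OCc2ccccc2)=CC1=O | intermediate
27 | (3R)-7-(benzyloxy)-3-{5-(benzyloxy)-2-[(3R,4S)-7-(benzyloxy)-3-[2,3-bis(benzyloxy)-4-methoxyphenyl]-3,4-dihydro-2H-chromen-4-yl]-3-methoxyphenyl}-3,4-dihydro-2H-chromen-2-ol (C2′ epimers) | COc1ccc([C@@H]2COc3cc(OCc4ccccc4)ccc3[C@H]2c2c(OC)cc(OCc3ccccc3)cc2[C@@H]2C(O)Oc3cc(OCc4ccccc4)ccc3C2)c(OCc2ccccc2)c1OCc1ccccc1 | intermediate
28 | (3R,4S)-7-(benzyloxy)-4-{4-(benzyloxy)-2-[(3R)-7-(benzyloxy)-3,4-dihydro-2H-chromen-3-yl]-6-methoxyphenyl}-3-[2,3-bis(benzyloxy)-4-methoxyphenyl]-3,4-dihydro-2H-chromene | COc1ccc([C@@H]2COc3cc(OCc4ccccc4)ccc3[C@H]2c2c(OC)cc(OCc3ccccc3)cc2[C@@H]2COc3cc(OCc4ccccc4)ccc3C2)c(OCc2ccccc2)c1OCc1ccccc1 | intermediate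
29 | (3R,4S)-3-(2,3-dihydroxy-4-methoxyphenyl)-4-{4-hydroxy-2-[(3R)-7-hydroxy-3,4-dihydro-2H-chromen-3-yl]-6-methoxyphenyl}-3,4-dihydro-2H-chromen-7-ol (CNP0227211.1) | COc1ccc([C@@H]2COc3cc(O)ccc3[C@H]2c2c(OC)cc(O)cc2[C@@H]2COc3cc(O)ccc3C2)c(O)c1O | target

**Step count and risks**

Total step count: 13. Longest linear sequence: 9 steps (steps 1, 2, 3, 4, 5, 8, 9, 12, 13).

Most likely to fail:

1. Step 8. The carbon–carbon bond must form between a methide carbon flanked by a doubly ortho-substituted aryl group and a hindered enamine; the addition may be too slow, so that aldehyde self-condensation takes over, or the trans (endo) preference may erode. Fallback, setting out from lactol 9 and aldehyde 17: the same (R)-amine catalyst with acid adds the enamine of 17 to the planar isochromanyl oxocarbenium ion derived from 9, and NaBH4 quench gives the (2R)-2-aryl-2-(isochroman-1-yl)ethanol F1. Mitsunobu etherification of F1 with 3-(benzyloxy)phenol gives the aryl ether F2. CF3CO2H then opens the isochroman of F2 to the C4 benzylic cation, stabilised by the para benzyloxy and ortho methoxy groups of ring C, and the tethered ring A attacks it para to its benzyloxy group and anti to ring B (intramolecular Friedel–Crafts alkylation). This closes the pyran ring trans and returns to the route at compound 20.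

2. Step 12. The alpha-aryl aldehyde centre may epimerise, either by renewed enamine formation on the open hydroxy-aldehyde form or by enol ether formation during the ionic reduction; the face selectivity may also suffer from the bulky ortho substituent on ring C, and the arylacetaldehyde may self-condense. Fallback, setting out from aldehyde 21: run the annulation at the carboxylic acid level. Pinnick oxidation (NaClO2) of 21 gives the arylacetic acid F3. Its pivalic mixed anhydride, with the enantiomer of the isothiourea HyperBTM that delivers 3′R and i-Pr2NEt, forms an ammonium enolate that adds to o-quinone methide 26 released from 25 and lactonises to the (3′R)-dihydrocoumarin F4, whose stereocentre alpha to a lactone is much less labile. Reduction of F4 with i-Bu2AlH at −78 °C gives lactol 27, where the route is rejoined.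

3. Step 3. The benzylic anion may be trapped incompletely by gaseous formaldehyde, which repolymerises, and may instead condense with the ester of a second molecule. Fallback, setting out from 5: quench the same lateral anion with CO2 to give the homophthalic half ester F5. BH3·THF then reduces only the carboxylic acid of F5 to hydroxy ester 7, which lactonises with catalytic TsOH to compound 8, where the route is rejoined.

**Further compounds**

F1 | step 8 | (2R)-2-[2,3-bis(benzyloxy)-4-methoxyphenyl]-2-[6-(benzyloxy)-8-methoxy-3,4-dihydro-1H-isochromen-1-yl]ethan-1-ol | COc1ccc([C@H](CO)C2OCCc3cc(OCc4ccccc4)cc(OC)c23)c(OCc2ccccc2)c1OCc1ccccc1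
F2 | step 8 | 3-(benzyloxy)phenyl ether of F1: 6-(benzyloxy)-1-{(1R)-2-[3-(benzyloxy)phenoxy]-1-[2,3-bis(benzyloxy)-4-methoxyphenyl]ethyl}-8-methoxy-3,4-dihydro-1H-isochromene | COc1ccc([C@H](COc2cccc(OCc3ccccc3)c2)C2OCCc3cc(OCc4ccccc4)cc(OC)c23)c(OCc2ccccc2)c1OCc1ccccc1
F3 | step 12 | 2-{5-(benzyloxy)-2-[(3R,4S)-7-(benzyloxy)-3-[2,3-bis(benzyloxy)-4-methoxyphenyl]-3,4-dihydro-2H-chromen-4-yl]-3-methoxyphenyl}acetic acid | COc1ccc([C@@H]2COc3cc(OCc4ccccc4)ccc3[C@H]2c2c(OC)cc(OCc3ccccc3)cc2CC(=O)O)c(OCc2ccccc2)c1OCc1ccccc1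
F4 | step 12 | (3R)-7-(benzyloxy)-3-{5-(benzyloxy)-2-[(3R,4S)-7-(benzyloxy)-3-[2,3-bis(benzyloxy)-4-methoxyphenyl]-3,4-dihydro-2H-chromen-4-yl]-3-methoxyphenyl}-3,4-dihydro-2H-chromen-2-one | COc1ccc([C@@H]2COc3cc(OCc4ccccc4)ccc3[C@H]2c2c(OC)cc(OCc3ccccc3)cc2[C@@H]2C(=O)Oc3cc(OCc4ccccc4)ccc3C2)c(OCc2ccccc2)c1OCc1ccccc1
F5 | step 3 | 2-[5-(benzyloxy)-3-methoxy-2-(methoxycarbonyl)phenyl]acetic acid | COC(=O)c1c(CC(=O)O)cc(OCc2ccccc2)cc1OC
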